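**Retrosynthetic overview**
- Benzyl octacosanoate is cut at the C7–C8 σ-bond of the acyl chain (C1 = ester carbonyl). This gives a henicosyl radical (C8–C28) and a 7-(benzyloxy)-7-oxoheptyl radical (C1–C7), both made by anodic decarboxylation and joined in one mixed Kolbe electrolysis of docosanoic acid with monobenzyl suberate.
- Enabling feature: C7 and C8 are plain CH2 groups inside the unbranched (CH2)26 chain, with C7 six carbons from the ester carbonyl C1 and no heteroatom, branch or π-system at or next to either carbon. Both halves therefore exist as simple carboxylic acids and give unstabilised primary radicals that combine rather than being oxidised further. The two CO2H groups are traceless activating groups, lost as CO2 in the coupling itself.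
- Monobenzyl suberate comes from suberic acid and benzyl alcohol by mono-Fischer esterification.
- Rings: none is formed. The only ring, the phenyl ring of the benzyl ester, is bought in with benzyl alcohol.

Key step: step 2

Remark: the target has no stereocentre and no stereogenic double bond, so it is a single achiral compound and no stereocontrol is required.

**Step 1**
Reactants: 1 suberic acid (octanedioic acid); 2 benzyl alcohol
Product: 3 8-(benzyloxy)-8-oxooctanoic acid (monobenzyl suberate)
Conditions: 1 (3 equiv), 2 (1 equiv), TsOH·H2O (cat.), toluene, reflux, Dean–Stark; cool and filter off excess 1; extract 3 into aq. NaHCO3, then acidify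
Reagents that add atoms: none
Why: Fischer esterification with azeotropic removal of water, where the excess of diacid should hold back double esterification and 3 is the only component that is both soluble in cold toluene and extractable into bicarbonate.

**Step 2**
Reactants: 3 8-(benzyloxy)-8-oxooctanoic acid; 4 docosanoic acid (behenic acid)
Product: 7 benzyl octacosanoate, via henicosyl radical 5 (not isolated), via 7-(benzyloxy)-7-oxoheptyl radical 6 (not isolated)
Conditions: undivided cell, smooth Pt anode / Pt cathode, constant current (ca. 0.25 A cm−2), MeOH–pyridine 3:1, Et3N (0.1 equiv per CO2H), 40–45 °C; 3 (3.5 equiv), 4 (1 equiv); stopped when the electrolyte reaches neutrality; acid/base wash, chromatography, crystallisation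
Reagents that add atoms: none
Why: Mixed Kolbe electrolysis (anodic decarboxylative radical cross-coupling): the carboxylates of 3 and 4 are each oxidised by one electron at the platinum anode, lose CO2 and give the primary radicals 6 and 5, which combine at the electrode surface to form the C7–C8 C(sp3)–C(sp3) bond while the carboxyl protons are reduced to H2 at the cathode. The closest known reaction type is the chain extension of a fatty acid by co-electrolysis with the half-ester of an α,ω-diacid (Brown–Walker variant of the Kolbe reaction), in which benzyl esters have precedent as spectator groups in methanol–pyridine. No ring is closed and no stereocentre is created. The step needs hetero- over homo-coupling and radical combination over further oxidation to the cation (Hofer–Moest path): the first is biased statistically by the excess of the cheap half-ester 3, so that most of radical 5 should meet radical 6, and the second by the substrate, since both radicals are primary, unbranched and carry no α-heteroatom or α-aryl group, supported by smooth Pt, high current density and a weakly acidic medium. The ester of 3 is six carbons from the radical centre and cannot cyclise or fragment, the carboxylate layer on the anode should shield the benzyl group from direct oxidation, and the amine-buffered electrolyte never becomes alkoxide-basic, so methanolysis of the benzyl ester should not compete.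

**Compound list**
1 | suberic acid (octanedioic acid) | OC(=O)CCCCCCC(=O)O | starting material
2 | benzyl alcohol | OCc1ccccc1 | starting material
3 | 8-(benzyloxy)-8-oxooctanoic acid (monobenzyl suberate) | OC(=O)CCCCCCC(=O)OCc1ccccc1 | intermediate
4 | docosanoic acid (behenic acid) | CCCCCCCCCCCCCCCCCCCCCC(=O)O | starting material
5 | henicosyl radical | CCCCCCCCCCCCCCCCCCCC[CH2] | intermediate (not isolated)
6 | 7-(benzyloxy)-7-oxoheptyl radical | [CH2]CCCCCC(=O)OCc1ccccc1 | intermediate (not isolated)
7 | benzyl octacosanoate | CCCCCCCCCCCCCCCCCCCCCCCCCCCC(=O)OCc1ccccc1 | target

**Total step count:** 2
**Longest linear sequence:** 2 steps (1 → 3 → 7)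

**Steps most likely to fail**
The route has only two steps, so both are listed. The key step is listed twice because two independent processes could defeat it.

Risk 1, step 2: statistical homo-coupling of each radical with itself and fouling of the anode by waxy deposits, which would lower the current efficiency and make the purification of 7 tedious. The fallback forms the same C7–C8 bond by a non-electrochemical, non-statistical alkyl–alkyl coupling. It sets out from 4 and 2 and comes back to the route at 7. Docosanoic acid 4 would be condensed with N-hydroxyphthalimide (DIC, cat. DMAP, CH2Cl2) to the redox-active ester 1,3-dioxoisoindolin-2-yl docosanoate F1. Separately, benzyl alcohol 2 would be esterified with commercial 7-bromoheptanoic acid (TsOH, toluene, Dean–Stark) to benzyl 7-bromoheptanoate F2. Zinc insertion (Zn dust, cat. I2, DMA, 70–80 °C) would turn this into [7-(benzyloxy)-7-oxoheptyl]zinc bromide F3. A nickel-catalysed decarboxylative Negishi coupling of F1 with F3 (NiCl2·glyme, 4,4'-di-tert-butyl-2,2'-bipyridine, THF–DMF, rt) should then give 7.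

Risk 2, step 2: loss of the benzyl group during electrolysis, by methanolysis of the ester near the cathode or by anodic oxidation at the benzylic position. The fallback carries the ester through the electrolysis as the methanol-inert methyl ester and brings in the benzyl group afterwards. It sets out from 1 and 4 and comes back at 7. Suberic acid 1 would be converted into its methyl half-ester, 8-methoxy-8-oxooctanoic acid F4 (MeOH, cat. H2SO4, then extractive separation). F4 would be co-electrolysed with 4 under the conditions of step 2 to give methyl octacosanoate F5. Titanate-catalysed transesterification of F5 with benzyl alcohol 2 (cat. Ti(OiPr)4, excess 2, toluene, reflux with removal of methanol) should then give 7.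

Risk 3, step 1: over-esterification of the symmetrical diacid and incomplete separation of the statistical mixture. The fallback desymmetrises by hydrolysis instead of by esterification. It sets out from 1 and 2 and comes back at 3. Suberic acid 1 would be esterified exhaustively with excess benzyl alcohol 2 (TsOH, toluene, Dean–Stark) to dibenzyl octanedioate F6. Selective monohydrolysis of F6 (aq. KOH, 1.0 equiv, THF–H2O, 0 °C, then HCl) should give 3.

**Further compounds**
F1 | step 2 | 1,3-dioxoisoindolin-2-yl docosanoate | CCCCCCCCCCCCCCCCCCCCCC(=O)ON1C(=O)c2ccccc2C1=O
F2 | step 2 | benzyl 7-bromoheptanoate | BrCCCCCCC(=O)OCc1ccccc1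
F3 | step 2 | [7-(benzyloxy)-7-oxoheptyl]zinc bromide | Br[Zn]CCCCCCC(=O)OCc1ccccc1
F4 | step 2 | 8-methoxy-8-oxooctanoic acid (methyl hydrogen suberate) | COC(=O)CCCCCCC(=O)O
F5 | step 2 | methyl octacosanoate | CCCCCCCCCCCCCCCCCCCCCCCCCCCC(=O)OC
F6 | step 1 | dibenzyl octanedioate | O=C(CCCCCCC(=O)OCc1ccccc1)OCc1ccccc1
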